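The 2H-pyran ring D is disconnected at its C3''=C4'' double bond. This leads back to a (2S)-flavanone whose ring B carries a vinyl group at C5' and identical 1,1-dimethylallyl ethers on both catechol oxygens, O3' and O4'. In one operation, ring-closing metathesis joins the vinyl carbon to the terminus of the O4' ether and closes ring D; brief heating then moves the untouched O3' ether by [3,3] shift to C2', its only free ortho carbon, as the prenyl group. The step exploits that the C2' prenyl group and the O1''–C2''–C3'' segment of ring D are the same C5 unit. C2 is set earlier by rhodium-catalysed asymmetric 1,4-addition to an 8-prenylchromone.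

Key step: step 9

Remark on the chemistry: flavanone locants are used (rings A and C unprimed, ring B primed with the pyran-bearing carbon as C5', pyran ring D double-primed as O1''–C2''–C3''=C4''), and carbonate 2 is made in step 1 because its commercial supply is not assumed.

Step 1
Reactants: 1 2-methylbut-3-en-2-ol
Product: 2 tert-butyl 2-methylbut-3-en-2-yl carbonate
Conditions: n-BuLi, THF, 0 °C; then Boc2O, 0 °C to rt
Reagents that add atoms: di-tert-butyl dicarbonate, CC(C)(C)OC(=O)OC(=O)OC(C)(C)C
Why: O-acylation of the lithium tert-alkoxide with Boc2O is the standard way to a tertiary allylic carbonate, the leaving group needed in step 2.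

Step 2
Reactants: 3 5-bromo-2,3-dihydroxybenzaldehyde; 2 tert-butyl 2-methylbut-3-en-2-yl carbonate
Product: 4 5-bromo-2,3-bis(2-methylbut-3-en-2-yloxy)benzaldehyde
Conditions: 2 (3 equiv), Pd(PPh3)4 (5 mol%), THF, 0 °C
Reagents that add atoms: none
Why: Tsuji–Trost allylic etherification, in which zerovalent palladium ionises 2 to a 1,1-dimethyl-π-allyl complex and tert-butoxide and each phenoxide should attack the more substituted allyl terminus under kinetic control at low temperature, as is known for vicinal bis(1,1-dimethylallyl) ethers of catechols, while the aryl bromide is inert to Pd(PPh3)4 at 0 °C.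

Step 3
Reactants: 4 5-bromo-2,3-bis(2-methylbut-3-en-2-yloxy)benzaldehyde
Product: 5 5-bromo-1-ethenyl-2,3-bis(2-methylbut-3-en-2-yloxy)benzene
Conditions: Ph3PCH3Br, KOtBu, THF, 0 °C
Reagents that add atoms: methyltriphenylphosphonium bromide, C[P+](c1ccccc1)(c1ccccc1)c1ccccc1.[Br-]
Why: Wittig methylenation of a non-enolisable aryl aldehyde with the unstabilised ylide is reliable and should leave the aryl bromide and the tertiary allyl ethers untouched.

Step 4
Reactants: 5 5-bromo-1-ethenyl-2,3-bis(2-methylbut-3-en-2-yloxy)benzene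
Product: 8 [3-ethenyl-4,5-bis(2-methylbut-3-en-2-yloxy)phenyl]boronic acid, via aryllithium 6 (not isolated), via lithium aryltriisopropoxyborate 7 (not isolated)
Conditions: n-BuLi (1.1 equiv) added to 5 + B(OiPr)3 (1.5 equiv), THF/toluene, −78 °C; then H2O, pH 6–7
Reagents that add atoms: triisopropyl borate, CC(C)OB(OC(C)C)OC(C)C; water, O
Why: Bromine–lithium exchange with in situ borylation, in which exchange at −78 °C should outrun addition of n-BuLi to the styrene, the aryllithium is trapped at once as the ate complex, and near-neutral hydrolysis gives the boronic acid without ionising the acid-sensitive tertiary ethers.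

Step 5
Reactants: 9 1-(2,4,6-trihydroxyphenyl)ethanone; 10 1-bromo-3-methylbut-2-ene
Product: 11 1-[2,4,6-trihydroxy-3-(3-methylbut-2-en-1-yl)phenyl]ethanone
Conditions: 10 (1.0 equiv), DBU, THF, rt
Reagents that add atoms: none
Why: C-alkylation of the ambident phloroglucinol-type phenoxide (Friedel–Crafts-like C-prenylation) is the known entry to 3-prenylphloroacetophenone, the two open ring carbons being equivalent by symmetry and one equivalent of bromide limiting dialkylation.

Step 6
Reactants: 11 1-[2,4,6-trihydroxy-3-(3-methylbut-2-en-1-yl)phenyl]ethanone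
Product: 12 1-[2-hydroxy-4,6-bis(methoxymethoxy)-3-(3-methylbut-2-en-1-yl)phenyl]ethanone
Conditions: MOMCl (2.2 equiv), iPr2NEt, CH2Cl2, 0 °C
Reagents that add atoms: chloromethyl methyl ether, COCCl
Why: Williamson-type acetal formation should cap the most acidic 4-OH and the less hindered of the two chelated phenols (6-OH), leaving the 2-OH that is flanked by prenyl and acetyl as the hydrogen-bonded phenol, which fixes the prenyl group at the later C8.

Step 7
Reactants: 12 1-[2-hydroxy-4,6-bis(methoxymethoxy)-3-(3-methylbut-2-en-1-yl)phenyl]ethanone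
Product: 14 5,7-bis(methoxymethoxy)-8-(3-methylbut-2-en-1-yl)-4H-chromen-4-one, via enaminone 13 (not isolated)
Conditions: Me2NCH(OMe)2, toluene, 100 °C; then AcOH, CH2Cl2, rt
Reagents that add atoms: N,N-dimethylformamide dimethyl acetal, COC(OC)N(C)C
Why: Enaminone chromone synthesis, in which the methyl ketone condenses with the amide acetal and mild acid then triggers conjugate addition of the only free phenol and loss of dimethylamine, AcOH being mild enough for the MOM ethers and the prenyl group.

Step 8
Reactants: 14 5,7-bis(methoxymethoxy)-8-(3-methylbut-2-en-1-yl)-4H-chromen-4-one; 8 [3-ethenyl-4,5-bis(2-methylbut-3-en-2-yloxy)phenyl]boronic acid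
Product: 15 (2S)-2-[3-ethenyl-4,5-bis(2-methylbut-3-en-2-yloxy)phenyl]-5,7-bis(methoxymethoxy)-8-(3-methylbut-2-en-1-yl)-2,3-dihydro-4H-chromen-4-one
Conditions: 8 (1.5 equiv), [Rh(OH)(cod)]2 (2.5 mol%), (S)-MeO-F12-BIPHEP [(S)-(6,6'-dimethoxybiphenyl-2,2'-diyl)bis(bis(3,4,5-trifluorophenyl)phosphane)] (5.5 mol%), CH2Cl2/H2O, 30 °C
Reagents that add atoms: none
Why: Hayashi–Miyaura asymmetric 1,4-addition, a known route from chromones to flavanones, in which transmetalation gives an aryl–rhodium species free of ortho substituents, the electron-poor (S)-bisphosphine is expected by the model for cyclic enones to direct carbometalation to the Re face of C2 and so set (2S) (the antipodal ligand is taken if the sense proves opposite), and hydrolysis of the rhodium enolate releases 15 under neutral conditions well below the temperature at which the tertiary allyl ethers rearrange.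

Step 9
Reactants: 15 (2S)-2-[3-ethenyl-4,5-bis(2-methylbut-3-en-2-yloxy)phenyl]-5,7-bis(methoxymethoxy)-8-(3-methylbut-2-en-1-yl)-2,3-dihydro-4H-chromen-4-one
Product: 17 (2S)-2-[8-hydroxy-2,2-dimethyl-7-(3-methylbut-2-en-1-yl)-2H-chromen-6-yl]-5,7-bis(methoxymethoxy)-8-(3-methylbut-2-en-1-yl)-2,3-dihydro-4H-chromen-4-one, via chromene ether 16 (not isolated)
Conditions: second-generation Grubbs catalyst RuCl2(H2IMes)(PCy3)(=CHPh) (5 mol%), toluene (5 mM), 40 °C; then ethyl vinyl ether; then 110 °C, one pot
Reagents that add atoms: none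
Why: The ruthenium benzylidene should initiate at the unhindered styrene on C5' and close ring D through a ruthenacyclobutane onto the neighbouring O4'–C(CH3)2–CH=CH2 terminus, forming the C3''=C4'' bond with loss of ethene (ring-closing metathesis of a 1,7-diene to a six-membered cis-alkene, the known route from 2-vinylaryl allyl ethers to 2H-chromenes, helped here by the gem-dimethyl group). After the carbene is quenched, warming lets the remaining O3' ether undergo an aromatic Claisen rearrangement through a chair transition state to C2', and tautomerisation of the dienone gives the 3'-phenol with the allyl unit inverted to a prenyl group, as is known for aryl 1,1-dimethylallyl ethers. No stereocentre is formed, and C2 should stay intact because the medium is neutral and the 5-oxygen is capped. Chemoselectivity among the four alkenes rests on ring size and substitution: the O3' ether could only close an eight-membered ring between two quaternary carbons, and the trisubstituted prenyl group on ring A is a poor metathesis partner. Site selectivity of the shift rests on C2' being the only ortho carbon that bears hydrogen, so that attack at the substituted C4' gives a dienone that cannot tautomerise and is expected to revert faster than it passes the allyl group on to the crowded C6'. Running the metathesis first removes the second allyl ether, so that the Claisen–Diels–Alder pathway open to vicinal bis(allyloxy)arenes cannot trap that dienone.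

Step 10
Reactants: 17 (2S)-2-[8-hydroxy-2,2-dimethyl-7-(3-methylbut-2-en-1-yl)-2H-chromen-6-yl]-5,7-bis(methoxymethoxy)-8-(3-methylbut-2-en-1-yl)-2,3-dihydro-4H-chromen-4-one
Product: 18 (2S)-5,7-dihydroxy-2-[8-hydroxy-2,2-dimethyl-7-(3-methylbut-2-en-1-yl)-2H-chromen-6-yl]-8-(3-methylbut-2-en-1-yl)-2,3-dihydro-4H-chromen-4-one
Conditions: HCl (3 M aq), MeOH, 40 °C
Reagents that add atoms: none
Why: Acid-catalysed transacetalisation of the two MOM ethers to methanol under dilute, cool conditions is the usual end game for prenylated flavanones and should spare the o-prenylphenols, the chromene and the C2 stereocentre, which does not epimerise in acid.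

Compound list
1 | 2-methylbut-3-en-2-ol | CC(C)(O)C=C | starting material
2 | tert-butyl 2-methylbut-3-en-2-yl carbonate | CC(C)(C)OC(=O)OC(C)(C)C=C | intermediate
3 | 5-bromo-2,3-dihydroxybenzaldehyde | O=Cc1cc(Br)cc(O)c1O | starting material
4 | 5-bromo-2,3-bis(2-methylbut-3-en-2-yloxy)benzaldehyde | O=Cc1cc(Br)cc(OC(C)(C)C=C)c1OC(C)(C)C=C | intermediate
5 | 5-bromo-1-ethenyl-2,3-bis(2-methylbut-3-en-2-yloxy)benzene | C=Cc1cc(Br)cc(OC(C)(C)C=C)c1OC(C)(C)C=C | intermediate
6 | [3-ethenyl-4,5-bis(2-methylbut-3-en-2-yloxy)phenyl]lithium | [Li]c1cc(C=C)c(OC(C)(C)C=C)c(OC(C)(C)C=C)c1 | intermediate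
7 | lithium [3-ethenyl-4,5-bis(2-methylbut-3-en-2-yloxy)phenyl]tri(propan-2-yloxy)borate | [Li+].CC(C)O[B-](OC(C)C)(OC(C)C)c1cc(C=C)c(OC(C)(C)C=C)c(OC(C)(C)C=C)c1 | intermediate
8 | [3-ethenyl-4,5-bis(2-methylbut-3-en-2-yloxy)phenyl]boronic acid | OB(O)c1cc(C=C)c(OC(C)(C)C=C)c(OC(C)(C)C=C)c1 | intermediate
9 | 1-(2,4,6-trihydroxyphenyl)ethanone | CC(=O)c1c(O)cc(O)cc1O | starting material
10 | 1-bromo-3-methylbut-2-ene | CC(C)=CCBr | starting material
11 | 1-[2,4,6-trihydroxy-3-(3-methylbut-2-en-1-yl)phenyl]ethanone | CC(=O)c1c(O)cc(O)c(CC=C(C)C)c1O | intermediate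
12 | 1-[2-hydroxy-4,6-bis(methoxymethoxy)-3-(3-methylbut-2-en-1-yl)phenyl]ethanone | CC(=O)c1c(OCOC)cc(OCOC)c(CC=C(C)C)c1O | intermediate
13 | (2E)-3-(dimethylamino)-1-[2-hydroxy-4,6-bis(methoxymethoxy)-3-(3-methylbut-2-en-1-yl)phenyl]prop-2-en-1-one | CN(C)/C=C/C(=O)c1c(OCOC)cc(OCOC)c(CC=C(C)C)c1O | intermediate
14 | 5,7-bis(methoxymethoxy)-8-(3-methylbut-2-en-1-yl)-4H-chromen-4-one | O=c1ccoc2c(CC=C(C)C)c(OCOC)cc(OCOC)c12 | intermediate
15 | (2S)-2-[3-ethenyl-4,5-bis(2-methylbut-3-en-2-yloxy)phenyl]-5,7-bis(methoxymethoxy)-8-(3-methylbut-2-en-1-yl)-2,3-dihydro-4H-chromen-4-one | C=Cc1cc([C@@H]2CC(=O)c3c(OCOC)cc(OCOC)c(CC=C(C)C)c3O2)cc(OC(C)(C)C=C)c1OC(C)(C)C=C | intermediate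
16 | (2S)-2-[2,2-dimethyl-8-(2-methylbut-3-en-2-yloxy)-2H-chromen-6-yl]-5,7-bis(methoxymethoxy)-8-(3-methylbut-2-en-1-yl)-2,3-dihydro-4H-chromen-4-one | CC1(C)C=Cc2cc([C@@H]3CC(=O)c4c(OCOC)cc(OCOC)c(CC=C(C)C)c4O3)cc(OC(C)(C)C=C)c2O1 | intermediate
17 | (2S)-2-[8-hydroxy-2,2-dimethyl-7-(3-methylbut-2-en-1-yl)-2H-chromen-6-yl]-5,7-bis(methoxymethoxy)-8-(3-methylbut-2-en-1-yl)-2,3-dihydro-4H-chromen-4-one | CC(C)=CCc1c([C@@H]2CC(=O)c3c(OCOC)cc(OCOC)c(CC=C(C)C)c3O2)cc2c(c1O)OC(C)(C)C=C2 | intermediate
18 | (2S)-5,7-dihydroxy-2-[8-hydroxy-2,2-dimethyl-7-(3-methylbut-2-en-1-yl)-2H-chromen-6-yl]-8-(3-methylbut-2-en-1-yl)-2,3-dihydro-4H-chromen-4-one | CC(C)=CCc1c([C@@H]2CC(=O)c3c(O)cc(O)c(CC=C(C)C)c3O2)cc2c(c1O)OC(C)(C)C=C2 | target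

Total step count: 10
Longest linear sequence: 7 steps (steps 1, 2, 3, 4, 8, 9, 10)

Steps most likely to fail

Step 8. The aryl–rhodium intermediate may be diverted before it adds to the electron-rich, slowly reacting chromone, either by insertion into the styrene of another molecule or by protonation (protodeboronation). Opening of the rhodium enolate to the chalcone would also erode the enantiomeric purity. The fallback moves the ring closure ahead of the coupling, so that no terminal styrene is present when the aryl–rhodium species forms. It sets out from 5: ring-closing metathesis (second-generation Grubbs catalyst RuCl2(H2IMes)(PCy3)(=CHPh), CH2Cl2, 40 °C) should give 6-bromo-2,2-dimethyl-8-(2-methylbut-3-en-2-yloxy)-2H-chromene F1. Bromine–lithium exchange and borylation as in step 4 should then give [2,2-dimethyl-8-(2-methylbut-3-en-2-yloxy)-2H-chromen-6-yl]boronic acid F2. Its 1,4-addition to 14 under the conditions of step 8 comes back to the route at 16, which is now isolated and heated in toluene at 110 °C to reach 17.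

Step 9. The sigmatropic half may lose site selectivity because C2' is flanked by the chromanone: attack at C4' followed by Cope shift to C6', or loss of isoprene, would compete, and residual ruthenium may isomerise alkenes during heating. The fallback runs the shift before the coupling, where the only open ortho carbon is flanked by bromine. It sets out from 5 and passes through the bromochromene F1 made as above. Heating F1 in toluene at 110 °C should give 6-bromo-2,2-dimethyl-7-(3-methylbut-2-en-1-yl)-2H-chromen-8-ol F3. Deprotonation and bromine–lithium exchange (n-BuLi, 2.2 equiv, B(OiPr)3, THF, −78 °C; then H2O) should give [8-hydroxy-2,2-dimethyl-7-(3-methylbut-2-en-1-yl)-2H-chromen-6-yl]boronic acid F4. Rhodium-catalysed 1,4-addition of this ortho-substituted boronic acid to 14, with higher catalyst loading and longer time, comes back to the route at 17.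

Step 2. The second etherification, at the chelated and doubly flanked 2-OH, may stall, or reversible ionisation by palladium may drain the kinetic tertiary ethers into linear prenyl ethers. The fallback builds the tertiary ethers by propargylic substitution and reduction instead of through a π-allyl complex. It sets out from 3: copper-catalysed etherification (3-chloro-3-methylbut-1-yne, CuCl2 (cat.), DBU, MeCN, 0 °C) should give 5-bromo-2,3-bis(2-methylbut-3-yn-2-yloxy)benzaldehyde F5. Semihydrogenation of both alkynes (H2, Pd/CaCO3 poisoned with Pb(OAc)2, quinoline, EtOAc, rt) comes back to the route at 4.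

Further compounds
F1 | step 8 | 6-bromo-2,2-dimethyl-8-(2-methylbut-3-en-2-yloxy)-2H-chromene | CC1(C)C=Cc2cc(Br)cc(OC(C)(C)C=C)c2O1
F2 | step 8 | [2,2-dimethyl-8-(2-methylbut-3-en-2-yloxy)-2H-chromen-6-yl]boronic acid | CC1(C)C=Cc2cc(B(O)O)cc(OC(C)(C)C=C)c2O1
F3 | step 9 | 6-bromo-2,2-dimethyl-7-(3-methylbut-2-en-1-yl)-2H-chromen-8-ol | CC(C)=CCc1c(Br)cc2c(c1O)OC(C)(C)C=C2
F4 | step 9 | [8-hydroxy-2,2-dimethyl-7-(3-methylbut-2-en-1-yl)-2H-chromen-6-yl]boronic acid | CC(C)=CCc1c(B(O)O)cc2c(c1O)OC(C)(C)C=C2
F5 | step 2 | 5-bromo-2,3-bis(2-methylbut-3-yn-2-yloxy)benzaldehyde | O=Cc1cc(Br)cc(OC(C)(C)C#C)c1OC(C)(C)C#C
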